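**Retrosynthetic overview**

1. The target is a norbornene-linked dimer of a guaianolide half (C-1 to C-15) and a eudesmanolide half (C-1′ to C-15′). The last operations are α-methylenation of the guaianolide lactone, acetylation of 2-OH and removal of a silyl group from 1′-OH.
2. C-2 is a one-carbon bridge between the bridgeheads C-1 and C-3 and carries only H and O. The cyclopentene C-1/C-5=C-4/C-3/C-2 can therefore be made by contracting the cyclohexene ring C-1/C-5=C-4/C-3/C(=O)/C(=N2) of a bicyclo[2.2.2]octenone (photo-Wolff). The extruded carbon stays as CO2H on C-2 and is then exchanged for oxygen by a radical decarboxylation on the open face over C-4=C-5.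
3. The bicyclo[2.2.2]octenone is the Diels–Alder adduct of the α-methylene lactone 18 (C-11′=C-13′) with a masked o-benzoquinone made by dearomatising the guaiacol 40. The guaiane five-membered ring is thus carved out of a benzene ring; the carbon bearing OMe becomes C-2 and the phenol carbon is the one that is lost.
4. Arene 40 comes from isocreosol: C-10 by Rh-catalysed conjugate arylation, C-7/C-8 by an Evans syn-aldol of a succinate, then γ-lactone, then the seven-membered ring by Friedel–Crafts acylation.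
5. Dienophile 18 comes from (S)-Wieland–Miescher ketone (rings A′/B′ given): 4′-methyl by γ-methylenation/hydrogenation, cis-lactone by enol triflate coupling, hydroboration and SN2 lactonisation. Overall ring order: lactone of 18; lactone and seven-membered ring of 40; bicyclo[2.2.2]octene; norbornene.

Key step: step 24

Remark: the drawn stereoisomer contains the eudesmanolide half in the absolute configuration opposite to plant-derived 1β-hydroxyalantolactone, so both halves are built by synthesis; in the arene intermediates the ring carbons are named by the guaiane numbers they will carry.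

---

**Part A. Dienophile 18**

Step 1
Reactants: 1 (S)-Wieland–Miescher ketone
Product: 2 (4aS,5S)-5-hydroxy-4a-methyl-4,4a,5,6,7,8-hexahydronaphthalen-2(3H)-one
Conditions: NaBH4 (0.3 equiv), EtOH, −10 °C
Reagents that add atoms: none
Why: Chemoselective borohydride reduction of the saturated ketone in the presence of the enone; hydride adds anti to the angular methyl, so the new 1′-OH is cis to it.

Step 2
Reactants: 2 (4aS,5S)-5-hydroxy-4a-methyl-4,4a,5,6,7,8-hexahydronaphthalen-2(3H)-one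
Product: 3 (4aS,5S)-5-(tert-butyldimethylsilyloxy)-4a-methyl-4,4a,5,6,7,8-hexahydronaphthalen-2(3H)-one
Conditions: TBSOTf, 2,6-lutidine, CH2Cl2, 0 °C
Reagents that add atoms: tert-butyldimethylsilyl triflate, CC(C)(C)[Si](C)(C)OS(=O)(=O)C(F)(F)F
Why: Silyl ether formation with the reactive triflate protects the hindered neopentyl alcohol until the last step; no stereocentre is touched.

Step 3
Reactants: 3 (4aS,5S)-5-(tert-butyldimethylsilyloxy)-4a-methyl-4,4a,5,6,7,8-hexahydronaphthalen-2(3H)-one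
Product: 4 (4aS,5S)-5-(tert-butyldimethylsilyloxy)-4a-methyl-8-methylidene-4,4a,5,6,7,8-hexahydronaphthalen-2(3H)-one
Conditions: CH2(OEt)2, POCl3, NaOAc, CHCl3, 60 °C
Reagents that add atoms: diethoxymethane, CCOCOCC
Why: γ-Methylenation of the enone through its dienol ether (alkoxymethylation at the γ-carbon then loss of ethanol, the protocol used for 6-methylene steroids) puts the future C-15′ on C-4′; no stereocentre is formed.

Step 4
Reactants: 4 (4aS,5S)-5-(tert-butyldimethylsilyloxy)-4a-methyl-8-methylidene-4,4a,5,6,7,8-hexahydronaphthalen-2(3H)-one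
Product: 5 (4aS,5S,8R)-5-(tert-butyldimethylsilyloxy)-4a,8-dimethyl-4,4a,5,6,7,8-hexahydronaphthalen-2(3H)-one
Conditions: H2 (1 atm), RhCl(PPh3)3 (5 mol %), benzene, 25 °C
Reagents that add atoms: none
Why: Homogeneous hydrogenation reduces only the unhindered exocyclic C=C and delivers H2 anti to the pseudoaxial angular methyl, so the 4′-methyl should end cis to it under kinetic control.

Step 5
Reactants: 5 (4aS,5S,8R)-5-(tert-butyldimethylsilyloxy)-4a,8-dimethyl-4,4a,5,6,7,8-hexahydronaphthalen-2(3H)-one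
Product: 7 (4aS,5S,8R)-5-(tert-butyldimethylsilyloxy)-4a,8-dimethyl-4,4a,5,6,7,8-hexahydronaphthalen-2-yl trifluoromethanesulfonate, via lithium dienolate 6 (not isolated)
Conditions: LiN(iPr)2, THF, −78 °C; then PhNTf2, −78 → 0 °C
Reagents that add atoms: N-phenylbis(trifluoromethanesulfonimide), O=S(=O)(N(c1ccccc1)S(=O)(=O)C(F)(F)F)C(F)(F)F
Why: Kinetic α′-deprotonation and O-triflation (enol triflate formation) fix the cross-conjugated diene C-5′=C-6′/C-7′=C-8′ without touching the γ-stereocentre C-4′.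

Step 6
Reactants: 7 (4aS,5S,8R)-5-(tert-butyldimethylsilyloxy)-4a,8-dimethyl-4,4a,5,6,7,8-hexahydronaphthalen-2-yl trifluoromethanesulfonate; 8 (2-ethoxy-2-oxoethyl)zinc bromide
Product: 9 ethyl 2-[(4aS,5S,8R)-5-(tert-butyldimethylsilyloxy)-4a,8-dimethyl-4,4a,5,6,7,8-hexahydronaphthalen-2-yl]acetate
Conditions: Pd(PPh3)4 (5 mol %, zerovalent palladium), THF/DMPU, 60 °C
Reagents that add atoms: none
Why: Negishi coupling of the Reformatsky reagent with the enol triflate attaches C-11′/C-12′ to C-7′.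

Step 7
Reactants: 9 ethyl 2-[(4aS,5S,8R)-5-(tert-butyldimethylsilyloxy)-4a,8-dimethyl-4,4a,5,6,7,8-hexahydronaphthalen-2-yl]acetate
Product: 11 ethyl 2-[(2R,3R,4aS,5S,8R)-5-(tert-butyldimethylsilyloxy)-3-hydroxy-4a,8-dimethyl-2,3,4,4a,5,6,7,8-octahydronaphthalen-2-yl]acetate, via 9-BBN adduct 10 (not isolated)
Conditions: 9-BBN, THF, 0 → 25 °C; then H2O2, NaOAc, H2O, 0 °C
Reagents that add atoms: hydrogen peroxide, OO
Why: Hydroboration–oxidation places boron on the terminal diene carbon C-8′ from the face anti to the angular methyl (syn addition), so H-7′ and 8′-OH are anti to that methyl and the C-7′ side chain is cis to it.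

Step 8
Reactants: 11 ethyl 2-[(2R,3R,4aS,5S,8R)-5-(tert-butyldimethylsilyloxy)-3-hydroxy-4a,8-dimethyl-2,3,4,4a,5,6,7,8-octahydronaphthalen-2-yl]acetate
Product: 12 the 3-methanesulfonate of 11 (same configuration)
Conditions: MsCl, Et3N, CH2Cl2, 0 °C
Reagents that add atoms: methanesulfonyl chloride, CS(=O)(=O)Cl
Why: Sulfonylation turns the equatorial 8′-OH into a leaving group with retention.

Step 9
Reactants: 12 the 3-methanesulfonate of 11
Product: 14 (1S,4R,7R,8S,10S)-1-(tert-butyldimethylsilyloxy)-13-noreudesm-5-en-12,8-olide (cis-fused γ-lactone), via lithium carboxylate 13 (not isolated)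
Conditions: LiOH, THF/H2O, 0 → 50 °C
Reagents that add atoms: lithium hydroxide, [Li+].[OH-]
Why: Saponification followed by intramolecular SN2 displacement of the mesylate by the carboxylate (5-exo-tet) inverts C-8′ and gives the cis-fused lactone syn to the angular methyl.

Step 10
Reactants: 14 (1S,4R,7R,8S,10S)-1-(tert-butyldimethylsilyloxy)-13-noreudesm-5-en-12,8-olide
Product: 18 (1S,4R,7S,8S,10S)-1-(tert-butyldimethylsilyloxy)eudesma-5,11(13)-dien-12,8-olide, via lithium enolate 15 (not isolated), via Mannich base 16 (not isolated), via ammonium iodide 17 (not isolated)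
Conditions: LiN(iPr)2, THF, −78 °C; CH2=NMe2+ I−, −78 → 25 °C; then MeI, MeOH; then NaHCO3, H2O/CH2Cl2
Reagents that add atoms: Eschenmoser's salt, C=[N+](C)C.[I-]
Why: Aminomethylation of the lactone enolate on its convex face, N-methylation and Hofmann-type elimination (α-methylenation) give the exocyclic C-11′=C-13′; the transient C-11′ centre is lost.

**Part B. Arene 40**

Step 11
Reactants: 19 2-methoxy-5-methylphenol (isocreosol)
Product: 20 2-isopropoxy-1-methoxy-4-methylbenzene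
Conditions: 2-bromopropane, K2CO3, DMF, 60 °C
Reagents that add atoms: 2-bromopropane, CC(C)Br
Why: Williamson ether synthesis gives a phenol ether that is a poor ortho-director and can later be cleaved beside the methyl ether.

Step 12
Reactants: 20 2-isopropoxy-1-methoxy-4-methylbenzene
Product: 23 (3-isopropoxy-2-methoxy-5-methylphenyl)boronic acid, via aryllithium 21 (not isolated), via dimethyl boronate 22 (not isolated)
Conditions: n-BuLi, TMEDA, Et2O, 0 °C; B(OMe)3, −78 → 25 °C; then HCl (1 M, aq.)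
Reagents that add atoms: trimethyl borate, COB(OC)OC; water, O
Why: Directed ortho-metalation next to OMe (the position next to O-iPr is flanked by the bulky ether and the ring methyl) followed by borylation marks the future C-1.

Step 13
Reactants: 23 (3-isopropoxy-2-methoxy-5-methylphenyl)boronic acid; 24 isopropyl (E)-but-2-enoate
Product: 25 isopropyl (R)-3-(3-isopropoxy-2-methoxy-5-methylphenyl)butanoate
Conditions: Rh(acac)(C2H4)2 (3 mol %), (S)-BINAP, dioxane/H2O (10:1), 100 °C
Reagents that add atoms: none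
Why: Rh-catalysed asymmetric conjugate arylation (Hayashi–Miyaura reaction); the (S)-BINAP aryl-rhodium species adds to the enoate face that gives the (R)-benzylic centre C-10.

Step 14
Reactants: 25 isopropyl (R)-3-(3-isopropoxy-2-methoxy-5-methylphenyl)butanoate
Product: 26 (R)-3-(3-isopropoxy-2-methoxy-5-methylphenyl)butanal
Conditions: iBu2AlH, toluene, −78 °C; then KNaC4H4O6 (aq.)
Reagents that add atoms: none
Why: Partial reduction of the ester through the stable tetrahedral aluminate gives the aldehyde (C-8) without touching C-10.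

Step 15
Reactants: 27 (S)-4-benzyloxazolidin-2-one; 28 4-(tert-butoxy)-4-oxobutanoic acid
Product: 30 tert-butyl 4-[(S)-4-benzyl-2-oxooxazolidin-3-yl]-4-oxobutanoate, via mixed pivalic anhydride 29 (not isolated)
Conditions: t-BuCOCl, Et3N, THF, −20 °C; then 27, LiCl, 25 °C
Reagents that add atoms: none
Why: N-Acylation of the oxazolidinone through the mixed anhydride gives the succinate imide carrying C-6, C-7, C-11 and C-12.

Step 16
Reactants: 30 tert-butyl 4-[(S)-4-benzyl-2-oxooxazolidin-3-yl]-4-oxobutanoate; 26 (R)-3-(3-isopropoxy-2-methoxy-5-methylphenyl)butanal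
Product: 33 tert-butyl (3S,4R,6R)-3-[(S)-4-benzyl-2-oxooxazolidine-3-carbonyl]-4-hydroxy-6-(3-isopropoxy-2-methoxy-5-methylphenyl)heptanoate, via boron enolate 31 (not isolated), via boron aldolate 32 (not isolated)
Conditions: n-Bu2BOTf, iPr2NEt, CH2Cl2, 0 °C; 26, −78 → 0 °C; then pH 7 buffer, MeOH, H2O2
Reagents that add atoms: none
Why: Evans syn-aldol: the Z-boron enolate of the imide reacts through a chair transition state on the face away from the benzyl group, which sets C-7 (S) and C-8 (R) under reagent control.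

Step 17
Reactants: 33 tert-butyl (3S,4R,6R)-3-[(S)-4-benzyl-2-oxooxazolidine-3-carbonyl]-4-hydroxy-6-(3-isopropoxy-2-methoxy-5-methylphenyl)heptanoate
Product: 35 (2S,3R,5R)-2-(2-tert-butoxy-2-oxoethyl)-3-hydroxy-5-(3-isopropoxy-2-methoxy-5-methylphenyl)hexanoic acid, via peroxy acid 34 (not isolated)
Conditions: LiOH, H2O2, THF/H2O, 0 °C; then Na2SO3; HCl to pH 2
Reagents that add atoms: hydrogen peroxide, OO
Why: Hydroperoxide attacks the exocyclic imide carbonyl (acyl substitution) and sulfite reduces the peracid, freeing the C-6 acid without epimerising C-7.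

Step 18
Reactants: 35 (2S,3R,5R)-2-(2-tert-butoxy-2-oxoethyl)-3-hydroxy-5-(3-isopropoxy-2-methoxy-5-methylphenyl)hexanoic acid
Product: 38 trans-fused aryl keto lactone (7S,8R,10R; C-6 ketone on aromatic C-5; γ-lactone O-8/C-12/C-11/C-7; O-iPr and OMe on the arene), via lactone acid 36 (not isolated), via mixed trifluoroacetic anhydride 37 (not isolated)
Conditions: CF3CO2H, CH2Cl2, 25 °C; then (CF3CO)2O, 0 → 25 °C
Reagents that add atoms: none
Why: Acidolysis of the tert-butyl ester with γ-lactonisation (trans, fixed by the syn-aldol) and then intramolecular Friedel–Crafts acylation at the only free position ortho to the tether, which is para to O-iPr, close the seven-membered ring.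

Step 19
Reactants: 38 trans-fused aryl keto lactone
Product: 39 trans-fused benzocycloheptene lactone (7S,8R,10R; C-6 is CH2; O-iPr on the arene)
Conditions: Et3SiH, CF3CO2H, 25 → 50 °C
Reagents that add atoms: none
Why: Ionic hydrogenation of the electron-rich aryl ketone (protonation then hydride transfer from silane, twice) gives the benzylic CH2 and removes the acidity at C-7.

Step 20
Reactants: 39 trans-fused benzocycloheptene lactone
Product: 40 guaiacol lactone (7S,8R,10R; free phenol next to aromatic C-3-H; OMe next to C-1)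
Conditions: BCl3, CH2Cl2, −78 → 0 °C; then H2O
Reagents that add atoms: none
Why: Lewis-acid dealkylation cleaves the secondary isopropyl ether much faster than the methyl ether and the lactone.

**Part C. Union, ring contraction and end game**

Step 21
Reactants: 40 guaiacol lactone; 18 (1S,4R,7S,8S,10S)-1-(tert-butyldimethylsilyloxy)eudesma-5,11(13)-dien-12,8-olide
Product: 42 bicyclo[2.2.2]octenone adduct (bonds C-13′–C-1 and C-11′–C-3; ketone on C-3; dimethyl ketal on C-1; C-12′ carbonyl syn to C-4=C-5), via masked o-benzoquinone 41 (not isolated)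
Conditions: PhI(OAc)2, MeOH, 0 °C; evaporate; then 18, toluene, 110 °C (sealed tube)
Reagents that add atoms: methanol, CO
Why: Oxidative dearomatisation of the guaiacol gives the 6,6-dimethoxycyclohexa-2,4-dienone, which adds 18 in a Diels–Alder reaction with the usual ortho regiochemistry (C-11′ to C-3 next to the ketone, CH2-13′ to the hindered C-1), anti to the pseudoaxial C-10 methyl, on the convex face of the cis-lactone and with the lactone carbonyl endo, which should set C-1, C-3 and C-11′.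

Step 22
Reactants: 42 bicyclo[2.2.2]octenone adduct
Product: 43 bicyclo[2.2.2]octenone with CH2 in place of the ketal carbon
Conditions: SmI2 (divalent samarium, 5 equiv), THF/MeOH, −78 → 0 °C
Reagents that add atoms: none
Why: Ketyl-mediated reductive cleavage of both α-alkoxy groups of the α,α-dimethoxy ketone leaves the enolisable CH2 needed for diazo transfer; lactones and silyl ether are not reduced.

Step 23
Reactants: 43 bicyclo[2.2.2]octenone with CH2 in place of the ketal carbon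
Product: 46 α-diazoketone (C=N2 on C-1; C=O on C-3), via lithium enolate 44 (not isolated), via trifluoroacetyl ketone 45 (not isolated)
Conditions: LiN(SiMe3)2 (1.1 equiv), THF, −78 °C; CF3CO2CH2CF3; then MeSO2N3, Et3N, H2O, MeCN, 25 °C
Reagents that add atoms: methanesulfonyl azide, CS(=O)(=O)N=[N+]=[N-]
Why: Detrifluoroacetylative diazo transfer (Regitz type); the ketone can enolise only toward the CH2 because the other α-carbon is a bridgehead, and it is more acidic than the lactone CH2.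

Step 24
Reactants: 46 α-diazoketone
Product: 48 norbornene-2-carboxylic acid (CO2H on the new C-2 and anti to C-4=C-5), via ketene 47 (not isolated)
Conditions: hν (365 nm), THF/H2O (5:1), 20 °C
Reagents that add atoms: water, O
Why: Light expels N2 from the diazoketone and, because diazo and carbonyl groups are held s-cis in the ring, the allylic bridgehead C-3 shifts from the carbonyl carbon to the diazo carbon in concert (Wolff rearrangement), giving ketene 47 in which the former diazo carbon is C-2; water then adds to the ketene. The closest known reaction type is the photochemical Wolff ring contraction of cyclic 2-diazoketones, the standard way from bicyclo[2.2.2]octan-2-ones to 7-substituted norbornanes. The cyclopentene C-1/C-5=C-4/C-3/C-2 is closed by this 1,2-carbon shift, that is by contraction of the six-membered ring C-1/C-5=C-4/C-3/C(=O)/C(=N2) by one atom, the excised carbonyl carbon remaining as CO2H on C-2 and the added strain being paid for by loss of N2. The only new stereocentre, C-2, is set when the ketene hydrate is protonated from the open face over C-4=C-5, which leaves CO2H over the C-13′/C-11′ bridge; this centre is erased in step 25, so either epimer serves, while C-1, C-3 and C-11′ keep their configuration. The step needs the shift to win over carbene reactions (addition to C-4=C-5, O–H insertion), which the concerted excited-state path of an s-cis diazoketone and the hindered tetrasubstituted alkene should secure, and it needs no regiocontrol because C-3 is the only carbon substituent on the acyl carbon.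

Step 25
Reactants: 48 norbornene-2-carboxylic acid
Product: 51 2-alcohol (2-OH syn to C-4=C-5 as in the target; 13-nor lactone; 1′-OTBS), via Barton ester 49 (not isolated), via hydroperoxide 50 (not isolated)
Conditions: 1-hydroxypyridine-2(1H)-thione, DCC, DMAP (cat.), CH2Cl2, 0 °C, dark; then O2, t-BuSH, toluene, hν (W lamp), 0 °C; then PPh3, 25 °C
Reagents that add atoms: dioxygen, O=O
Why: Barton decarboxylation with oxygen trapping: the C-2 radical should be captured by O2 on the open face over C-4=C-5, since the other face is shielded by the exo C-7′ and H-13′ of the two-carbon bridge, and PPh3 reduces the hydroperoxide to the alcohol.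

Step 26
Reactants: 51 2-alcohol
Product: 55 α-methylene lactone alcohol (C-11=C-13 installed; 2-OH free; 1′-OTBS), via dilithio salt 52 (not isolated), via Mannich base 53 (not isolated), via ammonium iodide 54 (not isolated)
Conditions: LiN(iPr)2 (2.5 equiv), THF, −78 °C; CH2=NMe2+ I−, −78 → 25 °C; then MeI, MeOH; then NaHCO3, H2O/CH2Cl2
Reagents that add atoms: Eschenmoser's salt, C=[N+](C)C.[I-]
Why: The guaianolide lactone is the only enolisable carbonyl (the spiro lactone has no α-hydrogen and the acetate is not yet present), so enolate aminomethylation, N-methylation and Hofmann-type elimination give the α-methylene lactone.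

Step 27
Reactants: 55 α-methylene lactone alcohol
Product: 56 1′-O-tert-butyldimethylsilyl ether of the target
Conditions: Ac2O, DMAP (cat.), pyridine, 25 °C
Reagents that add atoms: acetic anhydride, CC(=O)OC(C)=O
Why: Nucleophilic-catalysed acylation of the only free hydroxyl gives the 2-acetate with retention at C-2.

Step 28
Reactants: 56 1′-O-tert-butyldimethylsilyl ether of the target
Product: 57 target
Conditions: HF·pyridine, THF, 0 → 25 °C
Reagents that add atoms: none
Why: Fluoride-mediated desilylation frees 1′-OH under conditions that leave the acetate, both lactones and the alkenes untouched.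

---

**Compound list**

1 | (S)-Wieland–Miescher ketone | C[C@]12CCC(=O)C=C1CCCC2=O | starting material
2 | (4aS,5S)-5-hydroxy-4a-methyl-4,4a,5,6,7,8-hexahydronaphthalen-2(3H)-one | O=C1CC[C@@]2(C)C(=C1)CCC[C@@H]2O | intermediate
3 | (4aS,5S)-5-(tert-butyldimethylsilyloxy)-4a-methyl-4,4a,5,6,7,8-hexahydronaphthalen-2(3H)-one | O=C1CC[C@@]2(C)C(=C1)CCC[C@@H]2O[Si](C)(C)C(C)(C)C | intermediate
4 | (4aS,5S)-5-(tert-butyldimethylsilyloxy)-4a-methyl-8-methylidene-4,4a,5,6,7,8-hexahydronaphthalen-2(3H)-one | O=C1CC[C@@]2(C)C(=C1)C(=C)CC[C@@H]2O[Si](C)(C)C(C)(C)C | intermediate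
5 | (4aS,5S,8R)-5-(tert-butyldimethylsilyloxy)-4a,8-dimethyl-4,4a,5,6,7,8-hexahydronaphthalen-2(3H)-one | O=C1CC[C@@]2(C)C(=C1)[C@H](C)CC[C@@H]2O[Si](C)(C)C(C)(C)C | intermediate
6 | lithium dienolate of 5 (O–Li on C-2; C-2=C-3 and C-1=C-8a) | [Li]OC1=CC[C@@]2(C)C(=C1)[C@H](C)CC[C@@H]2O[Si](C)(C)C(C)(C)C | intermediate
7 | (4aS,5S,8R)-5-(tert-butyldimethylsilyloxy)-4a,8-dimethyl-4,4a,5,6,7,8-hexahydronaphthalen-2-yl trifluoromethanesulfonate | FC(F)(F)S(=O)(=O)OC1=CC[C@@]2(C)C(=C1)[C@H](C)CC[C@@H]2O[Si](C)(C)C(C)(C)C | intermediate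
8 | (2-ethoxy-2-oxoethyl)zinc bromide | CCOC(=O)C[Zn]Br | starting material
9 | ethyl 2-[(4aS,5S,8R)-5-(tert-butyldimethylsilyloxy)-4a,8-dimethyl-4,4a,5,6,7,8-hexahydronaphthalen-2-yl]acetate | CCOC(=O)CC1=CC[C@@]2(C)C(=C1)[C@H](C)CC[C@@H]2O[Si](C)(C)C(C)(C)C | intermediate
10 | 9-BBN adduct of 9 (boron on C-8′, anti to the angular methyl) | CCOC(=O)C[C@H]1[C@H](B4C5CCCC4CCC5)C[C@@]2(C)C(=C1)[C@H](C)CC[C@@H]2O[Si](C)(C)C(C)(C)C | intermediate
11 | ethyl 2-[(2R,3R,4aS,5S,8R)-5-(tert-butyldimethylsilyloxy)-3-hydroxy-4a,8-dimethyl-2,3,4,4a,5,6,7,8-octahydronaphthalen-2-yl]acetate | CCOC(=O)C[C@H]1[C@H](O)C[C@@]2(C)C(=C1)[C@H](C)CC[C@@H]2O[Si](C)(C)C(C)(C)C | intermediate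
12 | 3-methanesulfonate of 11 | CCOC(=O)C[C@H]1[C@H](OS(C)(=O)=O)C[C@@]2(C)C(=C1)[C@H](C)CC[C@@H]2O[Si](C)(C)C(C)(C)C | intermediate
13 | lithium carboxylate of 12 | [Li+].[O-]C(=O)C[C@H]1[C@H](OS(C)(=O)=O)C[C@@]2(C)C(=C1)[C@H](C)CC[C@@H]2O[Si](C)(C)C(C)(C)C | intermediate
14 | (1S,4R,7R,8S,10S)-1-(tert-butyldimethylsilyloxy)-13-noreudesm-5-en-12,8-olide | O=C1O[C@H]2C[C@@]3(C)C(=C[C@H]2C1)[C@H](C)CC[C@@H]3O[Si](C)(C)C(C)(C)C | intermediate
15 | lithium enolate of lactone 14 | C1(O[Li])O[C@H]2C[C@@]3(C)C(=C[C@H]2C=1)[C@H](C)CC[C@@H]3O[Si](C)(C)C(C)(C)C | intermediate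
16 | 11′-(dimethylaminomethyl) lactone (CH2NMe2 cis to H-7′) | O=C1O[C@H]2C[C@@]3(C)C(=C[C@H]2[C@@H]1CN(C)C)[C@H](C)CC[C@@H]3O[Si](C)(C)C(C)(C)C | intermediate
17 | trimethylammonium iodide of 16 | O=C1O[C@H]2C[C@@]3(C)C(=C[C@H]2[C@@H]1C[N+](C)(C)C)[C@H](C)CC[C@@H]3O[Si](C)(C)C(C)(C)C.[I-] | intermediate
18 | (1S,4R,7S,8S,10S)-1-(tert-butyldimethylsilyloxy)eudesma-5,11(13)-dien-12,8-olide | O=C1O[C@H]2C[C@@]3(C)C(=C[C@H]2C1=C)[C@H](C)CC[C@@H]3O[Si](C)(C)C(C)(C)C | intermediate
19 | 2-methoxy-5-methylphenol | COc1ccc(C)cc1O | starting material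
20 | 2-isopropoxy-1-methoxy-4-methylbenzene | COc1ccc(C)cc1OC(C)C | intermediate
21 | (3-isopropoxy-2-methoxy-5-methylphenyl)lithium | COc1c([Li])cc(C)cc1OC(C)C | intermediate
22 | dimethyl (3-isopropoxy-2-methoxy-5-methylphenyl)boronate | COB(OC)c1cc(C)cc(OC(C)C)c1OC | intermediate
23 | (3-isopropoxy-2-methoxy-5-methylphenyl)boronic acid | OB(O)c1cc(C)cc(OC(C)C)c1OC | intermediate
24 | isopropyl (E)-but-2-enoate | C/C=C/C(=O)OC(C)C | starting material
25 | isopropyl (R)-3-(3-isopropoxy-2-methoxy-5-methylphenyl)butanoate | C[C@H](CC(=O)OC(C)C)c1cc(C)cc(OC(C)C)c1OC | intermediate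
26 | (R)-3-(3-isopropoxy-2-methoxy-5-methylphenyl)butanal | C[C@H](CC=O)c1cc(C)cc(OC(C)C)c1OC | intermediate
27 | (S)-4-benzyloxazolidin-2-one | O=C1N[C@@H](Cc2ccccc2)CO1 | starting material
28 | 4-(tert-butoxy)-4-oxobutanoic acid | CC(C)(C)OC(=O)CCC(=O)O | starting material
29 | mixed pivalic anhydride of 28 | CC(C)(C)OC(=O)CCC(=O)OC(=O)C(C)(C)C | intermediate
30 | tert-butyl 4-[(S)-4-benzyl-2-oxooxazolidin-3-yl]-4-oxobutanoate | CC(C)(C)OC(=O)CCC(=O)N1[C@@H](Cc2ccccc2)COC1=O | intermediate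
31 | (Z)-dibutylboron enolate of 30 | CCCCB(CCCC)O/C(=C\CC(=O)OC(C)(C)C)N1[C@@H](Cc2ccccc2)COC1=O | intermediate
32 | dibutylboron aldolate of 33 | CC(C)(C)OC(=O)C[C@H](C(=O)N1[C@@H](Cc2ccccc2)COC1=O)[C@H](OB(CCCC)CCCC)C[C@@H](C)c1cc(C)cc(OC(C)C)c1OC | intermediate
33 | tert-butyl (3S,4R,6R)-3-[(S)-4-benzyl-2-oxooxazolidine-3-carbonyl]-4-hydroxy-6-(3-isopropoxy-2-methoxy-5-methylphenyl)heptanoate | CC(C)(C)OC(=O)C[C@H](C(=O)N1[C@@H](Cc2ccccc2)COC1=O)[C@H](O)C[C@@H](C)c1cc(C)cc(OC(C)C)c1OC | intermediate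
34 | peroxy acid of 35 | CC(C)(C)OC(=O)C[C@H](C(=O)OO)[C@H](O)C[C@@H](C)c1cc(C)cc(OC(C)C)c1OC | intermediate
35 | (2S,3R,5R)-2-(2-tert-butoxy-2-oxoethyl)-3-hydroxy-5-(3-isopropoxy-2-methoxy-5-methylphenyl)hexanoic acid | CC(C)(C)OC(=O)C[C@H](C(=O)O)[C@H](O)C[C@@H](C)c1cc(C)cc(OC(C)C)c1OC | intermediate
36 | (2R,3S)-2-[(R)-2-(3-isopropoxy-2-methoxy-5-methylphenyl)propyl]-5-oxotetrahydrofuran-3-carboxylic acid | C1C(=O)O[C@H](C[C@@H](C)c2cc(C)cc(OC(C)C)c2OC)[C@H]1C(=O)O | intermediate
37 | mixed trifluoroacetic anhydride of 36 | C1C(=O)O[C@H](C[C@@H](C)c2cc(C)cc(OC(C)C)c2OC)[C@H]1C(=O)OC(=O)C(F)(F)F | intermediate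
38 | trans-fused aryl keto lactone (7S,8R,10R; C-6 ketone) | C1C(=O)O[C@@H]2C[C@@H](C)c3c(OC)c(OC(C)C)cc(C)c3C(=O)[C@@H]12 | intermediate
39 | trans-fused benzocycloheptene lactone, isopropyl ether (7S,8R,10R) | C1C(=O)O[C@@H]2C[C@@H](C)c3c(OC)c(OC(C)C)cc(C)c3C[C@@H]12 | intermediate
40 | guaiacol lactone (7S,8R,10R; free phenol) | C1C(=O)O[C@@H]2C[C@@H](C)c3c(OC)c(O)cc(C)c3C[C@@H]12 | intermediate
41 | masked o-benzoquinone (6,6-dimethoxycyclohexa-2,4-dienone fused to the lactone-bearing seven-membered ring) | C1C(=O)O[C@@H]2C[C@@H](C)C3=C(C[C@@H]12)C(C)=CC(=O)C3(OC)OC | intermediate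
42 | bicyclo[2.2.2]octenone adduct (ketone on C-3; dimethyl ketal on C-1) | C1C(=O)O[C@@H]2C[C@@H](C)[C@]34C[C@]5(C(=O)O[C@H]6C[C@@]7(C)C(=C[C@H]65)[C@H](C)CC[C@@H]7O[Si](C)(C)C(C)(C)C)[C@H](C(C)=C3C[C@@H]12)C(=O)C4(OC)OC | intermediate
43 | bicyclo[2.2.2]octenone (CH2 on C-1) | C1C(=O)O[C@@H]2C[C@@H](C)[C@]34C[C@]5(C(=O)O[C@H]6C[C@@]7(C)C(=C[C@H]65)[C@H](C)CC[C@@H]7O[Si](C)(C)C(C)(C)C)[C@H](C(C)=C3C[C@@H]12)C(=O)C4 | intermediate
44 | lithium enolate of 43 | C1C(=O)O[C@@H]2C[C@@H](C)[C@]34C[C@]5(C(=O)O[C@H]6C[C@@]7(C)C(=C[C@H]65)[C@H](C)CC[C@@H]7O[Si](C)(C)C(C)(C)C)[C@H](C(C)=C3C[C@@H]12)C(O[Li])=C4 | intermediate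
45 | α-trifluoroacetyl ketone (chelated enol form) | C1C(=O)O[C@@H]2C[C@@H](C)[C@]34C[C@]5(C(=O)O[C@H]6C[C@@]7(C)C(=C[C@H]65)[C@H](C)CC[C@@H]7O[Si](C)(C)C(C)(C)C)[C@H](C(C)=C3C[C@@H]12)C(=O)/C4=C(\O)C(F)(F)F | intermediate
46 | α-diazoketone (C=N2 on C-1; C=O on C-3) | C1C(=O)O[C@@H]2C[C@@H](C)[C@]34C[C@]5(C(=O)O[C@H]6C[C@@]7(C)C(=C[C@H]65)[C@H](C)CC[C@@H]7O[Si](C)(C)C(C)(C)C)[C@H](C(C)=C3C[C@@H]12)C(=O)C4=[N+]=[N-] | intermediate
47 | ketene on C-2 of the norbornene | C1C(=O)O[C@@H]2C[C@@H](C)[C@]34C[C@]5(C(=O)O[C@H]6C[C@@]7(C)C(=C[C@H]65)[C@H](C)CC[C@@H]7O[Si](C)(C)C(C)(C)C)[C@H](C(C)=C3C[C@@H]12)C4=C=O | intermediate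
48 | norbornene-2-carboxylic acid (CO2H anti to C-4=C-5) | C1C(=O)O[C@@H]2C[C@@H](C)[C@]34C[C@]5(C(=O)O[C@H]6C[C@@]7(C)C(=C[C@H]65)[C@H](C)CC[C@@H]7O[Si](C)(C)C(C)(C)C)[C@H](C(C)=C3C[C@@H]12)[C@H]4C(=O)O | intermediate
49 | Barton ester of 48 (2-thioxopyridin-1(2H)-yl ester) | C1C(=O)O[C@@H]2C[C@@H](C)[C@]34C[C@]5(C(=O)O[C@H]6C[C@@]7(C)C(=C[C@H]65)[C@H](C)CC[C@@H]7O[Si](C)(C)C(C)(C)C)[C@H](C(C)=C3C[C@@H]12)[C@H]4C(=O)ON8C=CC=CC8=S | intermediate
50 | 2-hydroperoxide (OOH syn to C-4=C-5) | C1C(=O)O[C@@H]2C[C@@H](C)[C@]34C[C@]5(C(=O)O[C@H]6C[C@@]7(C)C(=C[C@H]65)[C@H](C)CC[C@@H]7O[Si](C)(C)C(C)(C)C)[C@H](C(C)=C3C[C@@H]12)[C@@H]4OO | intermediate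
51 | 2-alcohol (OH syn to C-4=C-5; 13-nor lactone; 1′-OTBS) | C1C(=O)O[C@@H]2C[C@@H](C)[C@]34C[C@]5(C(=O)O[C@H]6C[C@@]7(C)C(=C[C@H]65)[C@H](C)CC[C@@H]7O[Si](C)(C)C(C)(C)C)[C@H](C(C)=C3C[C@@H]12)[C@@H]4O | intermediate
52 | dilithio salt of 51 (2-alkoxide and lactone enolate) | C1=C(O[Li])O[C@@H]2C[C@@H](C)[C@]34C[C@]5(C(=O)O[C@H]6C[C@@]7(C)C(=C[C@H]65)[C@H](C)CC[C@@H]7O[Si](C)(C)C(C)(C)C)[C@H](C(C)=C3C[C@@H]12)[C@@H]4O[Li] | intermediate
53 | 11-(dimethylaminomethyl) lactone (CH2NMe2 cis to H-7) | CN(C)C[C@@H]1C(=O)O[C@@H]2C[C@@H](C)[C@]34C[C@]5(C(=O)O[C@H]6C[C@@]7(C)C(=C[C@H]65)[C@H](C)CC[C@@H]7O[Si](C)(C)C(C)(C)C)[C@H](C(C)=C3C[C@@H]12)[C@@H]4O | intermediate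
54 | trimethylammonium iodide of 53 | C[N+](C)(C)C[C@@H]1C(=O)O[C@@H]2C[C@@H](C)[C@]34C[C@]5(C(=O)O[C@H]6C[C@@]7(C)C(=C[C@H]65)[C@H](C)CC[C@@H]7O[Si](C)(C)C(C)(C)C)[C@H](C(C)=C3C[C@@H]12)[C@@H]4O.[I-] | intermediate
55 | 2-O-deacetyl-1′-O-tert-butyldimethylsilyl derivative of the target | C=C1C(=O)O[C@@H]2C[C@@H](C)[C@]34C[C@]5(C(=O)O[C@H]6C[C@@]7(C)C(=C[C@H]65)[C@H](C)CC[C@@H]7O[Si](C)(C)C(C)(C)C)[C@H](C(C)=C3C[C@@H]12)[C@@H]4O | intermediate
56 | 1′-O-tert-butyldimethylsilyl ether of the target | C=C1C(=O)O[C@@H]2C[C@@H](C)[C@]34C[C@]5(C(=O)O[C@H]6C[C@@]7(C)C(=C[C@H]65)[C@H](C)CC[C@@H]7O[Si](C)(C)C(C)(C)C)[C@H](C(C)=C3C[C@@H]12)[C@@H]4OC(C)=O | intermediate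
57 | target | C=C1C(=O)O[C@@H]2C[C@@H](C)[C@]34C[C@]5(C(=O)O[C@H]6C[C@@]7(C)C(=C[C@H]65)[C@H](C)CC[C@@H]7O)[C@H](C(C)=C3C[C@@H]12)[C@@H]4OC(C)=O | target

---

**Step count and risks**

Total step count: 28. Longest linear sequence: 18 steps (steps 1–10 and 21–28, from 1).

Steps most likely to fail:

Step 21. The bimolecular cycloaddition at the fully substituted diene terminus C-1 may be slower than dimerisation or decomposition of the dienone. Fallback: starting from 40, Wessely oxidation with Pb(OAc)4 in AcOH/CH2Cl2 gives the isolable o-quinol acetate, the 6-acetoxy-6-methoxycyclohexa-2,4-dienone F1 (either epimer at the acetal carbon serves). F1 is heated with 18 in xylene to give the acetoxy methoxy ketone adduct F2 by the same Diels–Alder mode, and SmI2 in THF/MeOH removes both α-oxygen groups, which rejoins the route at ketone 43.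

Step 25. Capture of the C-2 radical by the small O2 molecule may show poor facial selectivity. Fallback: starting from acid 48, coupling with N-hydroxyphthalimide (DIC, DMAP) gives the redox-active ester F3. Visible-light reduction (Ru(bpy)3(PF6)2, divalent ruthenium; Hantzsch ester; blue LED) in the presence of TEMPO gives the alkoxyamine F4, the bulky nitroxide reaching only the open face over C-4=C-5. Zn in AcOH cleaves the N–O bond, which rejoins the route at alcohol 51.

Step 9. Elimination of the mesylate or attack by hydroxide may compete with ring closure. Fallback: starting from alcohol 11, Dess–Martin periodinane gives the β,γ-unsaturated ketone F5. LiBH(s-Bu)3 at −78 °C adds hydride anti to the angular methyl to give the cis-hydroxy ester F6, which lactonises with TsOH in benzene, rejoining the route at lactone 14.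

Further compounds
F1 | step 21 | 6-acetoxy-6-methoxycyclohexa-2,4-dienone fused to the lactone-bearing seven-membered ring (o-quinol acetate from 40) | C1C(=O)O[C@@H]2C[C@@H](C)C3=C(C[C@@H]12)C(C)=CC(=O)C3(OC)OC(C)=O
F2 | step 21 | acetoxy methoxy ketone Diels–Alder adduct of F1 and 18 | C1C(=O)O[C@@H]2C[C@@H](C)[C@]34C[C@]5(C(=O)O[C@H]6C[C@@]7(C)C(=C[C@H]65)[C@H](C)CC[C@@H]7O[Si](C)(C)C(C)(C)C)[C@H](C(C)=C3C[C@@H]12)C(=O)C4(OC)OC(C)=O
F3 | step 25 | N-acyloxyphthalimide of acid 48 | C1C(=O)O[C@@H]2C[C@@H](C)[C@]34C[C@]5(C(=O)O[C@H]6C[C@@]7(C)C(=C[C@H]65)[C@H](C)CC[C@@H]7O[Si](C)(C)C(C)(C)C)[C@H](C(C)=C3C[C@@H]12)[C@H]4C(=O)ON8C(=O)c9ccccc9C8=O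
F4 | step 25 | 2-O-(2,2,6,6-tetramethylpiperidin-1-yl) ether (O syn to C-4=C-5) | C1C(=O)O[C@@H]2C[C@@H](C)[C@]34C[C@]5(C(=O)O[C@H]6C[C@@]7(C)C(=C[C@H]65)[C@H](C)CC[C@@H]7O[Si](C)(C)C(C)(C)C)[C@H](C(C)=C3C[C@@H]12)[C@@H]4ON8C(C)(C)CCCC8(C)C
F5 | step 9 | ethyl 2-[(2R,4aS,5S,8R)-5-(tert-butyldimethylsilyloxy)-4a,8-dimethyl-3-oxo-2,3,4,4a,5,6,7,8-octahydronaphthalen-2-yl]acetate | CCOC(=O)C[C@H]1C(=O)C[C@@]2(C)C(=C1)[C@H](C)CC[C@@H]2O[Si](C)(C)C(C)(C)C
F6 | step 9 | ethyl 2-[(2R,3S,4aS,5S,8R)-5-(tert-butyldimethylsilyloxy)-3-hydroxy-4a,8-dimethyl-2,3,4,4a,5,6,7,8-octahydronaphthalen-2-yl]acetate | CCOC(=O)C[C@H]1[C@@H](O)C[C@@]2(C)C(=C1)[C@H](C)CC[C@@H]2O[Si](C)(C)C(C)(C)C
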